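**Retrosynthetic overview**

1. Atom numbers are daucane numbers: C1 quaternary ring-fusion carbon (angular CH3), C2 (O-angeloyl), C3, C4 (tertiary carbinol, iPr), C5 ring-fusion CH, C6 (O-aroyl), C7, C8(CH3)=C9, C10. The two esters are cut last (C2 angelate, then C6 trimethoxybenzoate) and the C8 methyl is traced back to CO2Me.
2. Five-membered ring (C1–C5): opened at C4–C5, an intramolecular Mukaiyama aldol of a C5=C6 silyl enol ether onto a pendant isopropyl ketone (sets C4 and C5); the C6 carbinol comes from a hydroxyl-directed reduction.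
3. Seven-membered ring (C1, C5–C10): at that stage it is a 1,4-cycloheptadiene, C8=C9 of the target plus C5=C6 as the enol form of the C6 oxygen function, separated by the C7 methylene. This skipped diene is the Cope product of a cis-divinylcyclopropane, so the ring is the formal [4+3] adduct of the acyclic 2-silyloxydiene C7=C6(OSi)–C5=C1 and the vinylcarbene C8–C9=C10 (bonds C7–C8 and C10–C1, quaternary C1).
4. The diene is acyclic: C2 comes from an asymmetric methyl ketone aldol between 3-methylbutan-2-one and a silyloxydienal made in three steps from pyruvaldehyde dimethyl acetal. Ring order: seven-membered ring first (key step), five-membered ring second.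

Key step: step 9

Assumption: the senses of induction of (+)-Ipc2BCl (Si-face attack on the aldehyde) and of Rh2(S-DOSP)4 [DOSP = N-(4-dodecylphenylsulfonyl)prolinate] are taken from the accepted models for these reagents; if either proved reversed, the enantiomeric reagent would be used. Atom numbers in the text are daucane numbers, not the locants of the systematic names.

**Step 1**
Reactants: 1 1,1-dimethoxypropan-2-one; 2 diethyl (2-oxopropyl)phosphonate
Product: 3 (3E)-5,5-dimethoxy-4-methylpent-3-en-2-one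
Conditions: NaH, THF, 0 °C to 60 °C; minor (Z)-isomer removed by chromatography
Reagents that add atoms: none
Why: Horner–Wadsworth–Emmons olefination of an activated α,α-dialkoxy ketone, in which the (E)-alkene (acetyl trans to the bulkier acetal carbon) should predominate.

**Step 2**
Reactants: 3 (3E)-5,5-dimethoxy-4-methylpent-3-en-2-one
Product: 4 (2E)-2-methyl-4-oxopent-2-enal
Conditions: 1 M aq. HCl, THF, 0 °C to rt
Reagents that add atoms: water, O
Why: Acid hydrolysis of the dimethyl acetal, with the (E) geometry of the ene-dicarbonyl unit retained.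

**Step 3**
Reactants: 4 (2E)-2-methyl-4-oxopent-2-enal
Product: 5 (2E)-4-[(tert-butyldimethylsilyl)oxy]-2-methylpenta-2,4-dienal
Conditions: TBSOTf, Et3N, CH2Cl2, −78 °C to 0 °C
Reagents that add atoms: tert-butyldimethylsilyl trifluoromethanesulfonate, CC(C)(C)[Si](C)(C)OS(=O)(=O)C(F)(F)F
Why: Soft enolisation (silyl triflate/amine) of the methyl ketone at the kinetically favoured α′-methyl group gives the cross-conjugated 2-silyloxydiene, and the aldehyde, which has no α-hydrogen, is left untouched.

**Step 4**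
Reactants: 5 (2E)-4-[(tert-butyldimethylsilyl)oxy]-2-methylpenta-2,4-dienal; 6 3-methylbutan-2-one
Product: 9 (5S,6E)-8-[(tert-butyldimethylsilyl)oxy]-5-hydroxy-2,6-dimethylnona-6,8-dien-3-one, via enol borinate 7 (not isolated), via boron aldolate 8 (not isolated)
Conditions: 6, (+)-Ipc2BCl, Et3N, Et2O, 0 °C; then 5, −78 °C to −20 °C; then H2O2, MeOH, pH 7 buffer, 0 °C
Reagents that add atoms: (+)-B-chlorodiisopinocampheylborane, ClB([C@H]1C[C@H]2C[C@@H]([C@@H]1C)C2(C)C)[C@H]1C[C@H]2C[C@@H]([C@@H]1C)C2(C)C (boron fragment of 7 and 8 only, no atoms in 9)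
Why: Diisopinocampheylboron-mediated aldol addition of the regioselectively formed methyl-side enol borinate through a twist-boat transition state, in which the reagent directs attack to the Si face of the α-methyl enal and so sets the (S) carbinol centre (daucane C2); the enantioselectivity of this reagent with methyl ketones is expected to be only moderate.

**Step 5**
Reactants: 9 (5S,6E)-8-[(tert-butyldimethylsilyl)oxy]-5-hydroxy-2,6-dimethylnona-6,8-dien-3-one
Product: 10 (5S,6E)-5,8-bis[(tert-butyldimethylsilyl)oxy]-2,6-dimethylnona-6,8-dien-3-one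
Conditions: TBSOTf, 2,6-lutidine, CH2Cl2, −78 °C
Reagents that add atoms: tert-butyldimethylsilyl trifluoromethanesulfonate, CC(C)(C)[Si](C)(C)OS(=O)(=O)C(F)(F)F
Why: Silylation of the secondary alcohol with a silyl triflate and a hindered pyridine base at low temperature, conditions under which the hindered isopropyl ketone is not enolised and the carbinol stereocentre is untouched.

**Step 6**
Reactants: 11 methyl acetoacetate
Product: 12 methyl 2-diazo-3-oxobutanoate
Conditions: 4-acetamidobenzenesulfonyl azide, Et3N, MeCN, 0 °C to rt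
Reagents that add atoms: 4-acetamidobenzenesulfonyl azide, CC(=O)Nc1ccc(cc1)S(=O)(=O)N=[N+]=[N-]
Why: Regitz diazo transfer to an active methylene compound.

**Step 7**
Reactants: 12 methyl 2-diazo-3-oxobutanoate
Product: 13 methyl 2-diazo-3-hydroxybutanoate (racemic)
Conditions: NaBH4, MeOH, 0 °C
Reagents that add atoms: none
Why: Chemoselective borohydride reduction of the ketone beside the diazo carbon; the racemic carbinol centre is removed in step 8.

**Step 8**
Reactants: 13 methyl 2-diazo-3-hydroxybutanoate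
Product: 14 methyl 2-diazobut-3-enoate
Conditions: POCl3, Et3N, CH2Cl2, 0 °C; cold pentane solution used at once
Reagents that add atoms: none
Why: Dehydration of the β-hydroxy diazo ester through its dichlorophosphate by base-induced elimination; the vinyldiazo ester cyclises to a pyrazole on standing and is therefore used immediately.

**Step 9**
Reactants: 10 (5S,6E)-5,8-bis[(tert-butyldimethylsilyl)oxy]-2,6-dimethylnona-6,8-dien-3-one; 14 methyl 2-diazobut-3-enoate
Product: 16 methyl (4R)-6-[(tert-butyldimethylsilyl)oxy]-4-{(1S)-1-[(tert-butyldimethylsilyl)oxy]-4-methyl-3-oxopentyl}-4-methylcyclohepta-1,5-diene-1-carboxylate, via cis-divinylcyclopropane 15 (not isolated)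
Conditions: Rh2(S-DOSP)4 (2 mol %), hexanes, −40 °C, slow addition of 14 (3 equiv); then rt, then 60 °C
Reagents that add atoms: none
Why: The rhodium carbenoid from 14 cyclopropanates the electron-rich terminal C7=C6(OSi) alkene of the 2-silyloxydiene (bond C7–C8 and a transient C6–C8 bond) with the dienyl residue cis to the vinyl group, and the cis-divinylcyclopropane 15 then undergoes a [3,3]-sigmatropic (Cope) rearrangement through the obligatory boat transition state, which breaks C6–C8 and forms C10–C1, so that the seven-membered ring (C1, C5, C6, C7, C8, C9, C10) is closed in a formal [4+3] cycloaddition. The closest known reaction type is the tandem cyclopropanation/Cope rearrangement of vinyldiazoacetates with dienes under chiral dirhodium tetraprolinate catalysis, which is established for 2-silyloxydienes and for trisubstituted diene termini that become quaternary centres. The only new stereocentre, C1, is controlled by the catalyst: Rh2(S-DOSP)4 fixes the absolute configuration of the cyclopropane at a site remote from the C2 stereocentre, and the stereospecific boat Cope step translates it, through the (E) geometry of C5=C1 (methyl inside, C2 chain outside), into the (R) configuration at C1. The step needs chemoselectivity for the silyloxy-substituted terminal alkene over the trisubstituted C5=C1 alkene and the ketone, which the preference of donor/acceptor carbenoids for electron-rich 1,1-disubstituted alkenes secures, and the hydrocarbon solvent suppresses reaction at the unsubstituted vinyl terminus of the carbenoid. Warming completes the Cope step, which is slowed by the inward methyl group. The product carries C8=C9 in its final position and a regiodefined C5=C6 silyl enol ether for the next ring closure, and diene derived from the minor aldol enantiomer emerges here as a separable diastereomer.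

**Step 10**
Reactants: 16 methyl (4R)-6-[(tert-butyldimethylsilyl)oxy]-4-{(1S)-1-[(tert-butyldimethylsilyl)oxy]-4-methyl-3-oxopentyl}-4-methylcyclohepta-1,5-diene-1-carboxylate
Product: 17 methyl (1S,3S,3aS,8aR)-1-[(tert-butyldimethylsilyl)oxy]-3-hydroxy-8a-methyl-4-oxo-3-(propan-2-yl)-1,2,3,3a,4,5,8,8a-octahydroazulene-6-carboxylate
Conditions: TiCl4, CH2Cl2, −78 °C; cold aq. NaHCO3; product used without delay
Reagents that add atoms: none
Why: Intramolecular Mukaiyama aldol addition (5-(enolexo)-exo-trig) of the C5=C6 silyl enol ether to the TiCl4-activated isopropyl ketone closes the cyclopentane; the three-atom tether from C1 can reach only the face of C5 that gives the cis ring fusion, and the isopropyl group should take the outside position so that the C4 oxygen ends cis to C6, the only arrangement in which the titanium aldolate can chelate the C6 carbonyl.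

**Step 11**
Reactants: 17 methyl (1S,3S,3aS,8aR)-1-[(tert-butyldimethylsilyl)oxy]-3-hydroxy-8a-methyl-4-oxo-3-(propan-2-yl)-1,2,3,3a,4,5,8,8a-octahydroazulene-6-carboxylate
Product: 18 methyl (1S,3S,3aR,4R,8aR)-1-[(tert-butyldimethylsilyl)oxy]-3,4-dihydroxy-8a-methyl-3-(propan-2-yl)-1,2,3,3a,4,5,8,8a-octahydroazulene-6-carboxylate
Conditions: Me4NBH(OAc)3, MeCN/AcOH, −30 °C
Reagents that add atoms: none
Why: Evans–Saksena reduction, in which the C4 hydroxyl binds the triacetoxyborohydride and delivers hydride intramolecularly to the face of the C6 ketone on which C4 lies, giving the C6 alcohol trans to C4 and cis to H5 as in the target while the enoate and the silyl ether stay inert.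

**Step 12**
Reactants: 18 methyl (1S,3S,3aR,4R,8aR)-1-[(tert-butyldimethylsilyl)oxy]-3,4-dihydroxy-8a-methyl-3-(propan-2-yl)-1,2,3,3a,4,5,8,8a-octahydroazulene-6-carboxylate
Product: 19 (1S,3S,3aR,4R,8aR)-1-[(tert-butyldimethylsilyl)oxy]-6-(hydroxymethyl)-8a-methyl-3-(propan-2-yl)-1,2,3,3a,4,5,8,8a-octahydroazulene-3,4-diol
Conditions: iBu2AlH (5 equiv), CH2Cl2, −78 °C to 0 °C; Rochelle salt work-up
Reagents that add atoms: none
Why: 1,2-Reduction of the α,β-unsaturated methyl ester to the primary allylic alcohol with no stereocentre touched.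

**Step 13**
Reactants: 19 (1S,3S,3aR,4R,8aR)-1-[(tert-butyldimethylsilyl)oxy]-6-(hydroxymethyl)-8a-methyl-3-(propan-2-yl)-1,2,3,3a,4,5,8,8a-octahydroazulene-3,4-diol
Product: 21 (1S,3S,3aR,4R,8aR)-1-[(tert-butyldimethylsilyl)oxy]-6,8a-dimethyl-3-(propan-2-yl)-1,2,3,3a,4,5,8,8a-octahydroazulene-3,4-diol, via allylic sulfate 20 (not isolated)
Conditions: SO3·pyridine (1.2 equiv), THF, 0 °C; then LiAlH4, 0 °C to rt
Reagents that add atoms: sulfur trioxide–pyridine complex, O=S(=O)=O.c1ccncc1 (sulfate group of 20 only, no atoms in 21)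
Why: Selective sulfation of the unhindered primary allylic hydroxyl followed by hydride displacement of the allylic sulfate monoester (SN2, without allylic transposition) turns CH2OH into the C8 methyl group, and a hindered secondary sulfate, should it form, is not displaced and returns the alcohol on work-up.

**Step 14**
Reactants: 21 (1S,3S,3aR,4R,8aR)-1-[(tert-butyldimethylsilyl)oxy]-6,8a-dimethyl-3-(propan-2-yl)-1,2,3,3a,4,5,8,8a-octahydroazulene-3,4-diol; 22 3,4,5-trimethoxybenzoyl chloride
Product: 23 (1S,3S,3aR,4R,8aR)-1-[(tert-butyldimethylsilyl)oxy]-3-hydroxy-6,8a-dimethyl-3-(propan-2-yl)-1,2,3,3a,4,5,8,8a-octahydroazulen-4-yl 3,4,5-trimethoxybenzoate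
Conditions: Et3N, DMAP, CH2Cl2, rt
Reagents that add atoms: none
Why: DMAP-catalysed acylation of the secondary C6 hydroxyl, under which the tertiary C4 hydroxyl does not react.

**Step 15**
Reactants: 23 (1S,3S,3aR,4R,8aR)-1-[(tert-butyldimethylsilyl)oxy]-3-hydroxy-6,8a-dimethyl-3-(propan-2-yl)-1,2,3,3a,4,5,8,8a-octahydroazulen-4-yl 3,4,5-trimethoxybenzoate
Product: 24 (1S,3S,3aR,4R,8aR)-1,3-dihydroxy-6,8a-dimethyl-3-(propan-2-yl)-1,2,3,3a,4,5,8,8a-octahydroazulen-4-yl 3,4,5-trimethoxybenzoate
Conditions: HF·pyridine, pyridine, THF, 0 °C to rt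
Reagents that add atoms: none
Why: Fluoride cleavage of the secondary silyl ether under buffered conditions that leave the aryl ester, the tertiary alcohol and the trisubstituted alkene untouched.

**Step 16**
Reactants: 24 (1S,3S,3aR,4R,8aR)-1,3-dihydroxy-6,8a-dimethyl-3-(propan-2-yl)-1,2,3,3a,4,5,8,8a-octahydroazulen-4-yl 3,4,5-trimethoxybenzoate; 25 angelic acid
Product: 27 (1S,3S,3aR,4R,8aR)-3-hydroxy-6,8a-dimethyl-3-(propan-2-yl)-4-[(3,4,5-trimethoxybenzoyl)oxy]-1,2,3,3a,4,5,8,8a-octahydroazulen-1-yl (2Z)-2-methylbut-2-enoate, via mixed anhydride 26 (not isolated)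
Conditions: 25, 2,4,6-trichlorobenzoyl chloride, Et3N, toluene, rt; then 24, 80 °C
Reagents that add atoms: 2,4,6-trichlorobenzoyl chloride, O=C(Cl)c1c(Cl)cc(Cl)cc1Cl (aroyl part of 26 only, no atoms in 27)
Why: Yamaguchi-type esterification through the angelic 2,4,6-trichlorobenzoic mixed anhydride without a nucleophilic catalyst, conditions under which the (Z)-2-methylbut-2-enoyl group should be transferred to the secondary C2 hydroxyl without isomerisation to the tiglate while the tertiary hydroxyl stays free.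

**Compound list**

1 | 1,1-dimethoxypropan-2-one | CC(=O)C(OC)OC | starting material
2 | diethyl (2-oxopropyl)phosphonate | CCOP(=O)(CC(C)=O)OCC | starting material
3 | (3E)-5,5-dimethoxy-4-methylpent-3-en-2-one | CC(=O)/C=C(\C)C(OC)OC | intermediate
4 | (2E)-2-methyl-4-oxopent-2-enal | CC(=O)/C=C(\C)C=O | intermediate
5 | (2E)-4-[(tert-butyldimethylsilyl)oxy]-2-methylpenta-2,4-dienal | C=C(O[Si](C)(C)C(C)(C)C)/C=C(\C)C=O | intermediate
6 | 3-methylbutan-2-one | CC(=O)C(C)C | starting material
7 | 3-methylbut-1-en-2-yl diisopinocampheylborinate (enol borinate of 6) | C=C(OB([C@H]1C[C@H]2C[C@@H]([C@@H]1C)C2(C)C)[C@H]1C[C@H]2C[C@@H]([C@@H]1C)C2(C)C)C(C)C | intermediate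
8 | diisopinocampheylboron aldolate of 9 | C=C(O[Si](C)(C)C(C)(C)C)/C=C(\C)[C@@H](OB([C@H]1C[C@H]2C[C@@H]([C@@H]1C)C2(C)C)[C@H]1C[C@H]2C[C@@H]([C@@H]1C)C2(C)C)CC(=O)C(C)C | intermediate
9 | (5S,6E)-8-[(tert-butyldimethylsilyl)oxy]-5-hydroxy-2,6-dimethylnona-6,8-dien-3-one | C=C(O[Si](C)(C)C(C)(C)C)/C=C(\C)[C@@H](O)CC(=O)C(C)C | intermediate
10 | (5S,6E)-5,8-bis[(tert-butyldimethylsilyl)oxy]-2,6-dimethylnona-6,8-dien-3-one | C=C(O[Si](C)(C)C(C)(C)C)/C=C(\C)[C@@H](O[Si](C)(C)C(C)(C)C)CC(=O)C(C)C | intermediate
11 | methyl acetoacetate | CC(=O)CC(=O)OC | starting material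
12 | methyl 2-diazo-3-oxobutanoate | CC(=O)C(=[N+]=[N-])C(=O)OC | intermediate
13 | methyl 2-diazo-3-hydroxybutanoate (racemic) | CC(O)C(=[N+]=[N-])C(=O)OC | intermediate
14 | methyl 2-diazobut-3-enoate | C=CC(=[N+]=[N-])C(=O)OC | intermediate
15 | methyl (1S,2R)-2-[(tert-butyldimethylsilyl)oxy]-2-{(1E,3S)-3-[(tert-butyldimethylsilyl)oxy]-2,6-dimethyl-5-oxohept-1-en-1-yl}-1-ethenylcyclopropane-1-carboxylate | COC(=O)[C@]1(C=C)C[C@@]1(O[Si](C)(C)C(C)(C)C)/C=C(\C)[C@@H](O[Si](C)(C)C(C)(C)C)CC(=O)C(C)C | intermediate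
16 | methyl (4R)-6-[(tert-butyldimethylsilyl)oxy]-4-{(1S)-1-[(tert-butyldimethylsilyl)oxy]-4-methyl-3-oxopentyl}-4-methylcyclohepta-1,5-diene-1-carboxylate | COC(=O)C1=CC[C@@](C)([C@@H](O[Si](C)(C)C(C)(C)C)CC(=O)C(C)C)C=C(O[Si](C)(C)C(C)(C)C)C1 | intermediate
17 | methyl (1S,3S,3aS,8aR)-1-[(tert-butyldimethylsilyl)oxy]-3-hydroxy-8a-methyl-4-oxo-3-(propan-2-yl)-1,2,3,3a,4,5,8,8a-octahydroazulene-6-carboxylate | CC(C)(C)[Si](C)(C)O[C@H]1C[C@](O)(C(C)C)[C@H]2C(=O)CC(C(=O)OC)=CC[C@@]12C | intermediate
18 | methyl (1S,3S,3aR,4R,8aR)-1-[(tert-butyldimethylsilyl)oxy]-3,4-dihydroxy-8a-methyl-3-(propan-2-yl)-1,2,3,3a,4,5,8,8a-octahydroazulene-6-carboxylate | CC(C)(C)[Si](C)(C)O[C@H]1C[C@](O)(C(C)C)[C@H]2[C@H](O)CC(C(=O)OC)=CC[C@@]12C | intermediate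
19 | (1S,3S,3aR,4R,8aR)-1-[(tert-butyldimethylsilyl)oxy]-6-(hydroxymethyl)-8a-methyl-3-(propan-2-yl)-1,2,3,3a,4,5,8,8a-octahydroazulene-3,4-diol | CC(C)(C)[Si](C)(C)O[C@H]1C[C@](O)(C(C)C)[C@H]2[C@H](O)CC(CO)=CC[C@@]12C | intermediate
20 | pyridinium sulfate monoester of the primary allylic alcohol of 19 | CC(C)(C)[Si](C)(C)O[C@H]1C[C@](O)(C(C)C)[C@H]2[C@H](O)CC(COS(=O)(=O)[O-])=CC[C@@]12C.c1cc[nH+]cc1 | intermediate
21 | (1S,3S,3aR,4R,8aR)-1-[(tert-butyldimethylsilyl)oxy]-6,8a-dimethyl-3-(propan-2-yl)-1,2,3,3a,4,5,8,8a-octahydroazulene-3,4-diol | CC(C)(C)[Si](C)(C)O[C@H]1C[C@](O)(C(C)C)[C@H]2[C@H](O)CC(C)=CC[C@@]12C | intermediate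
22 | 3,4,5-trimethoxybenzoyl chloride | COc1cc(cc(OC)c1OC)C(Cl)=O | starting material
23 | (1S,3S,3aR,4R,8aR)-1-[(tert-butyldimethylsilyl)oxy]-3-hydroxy-6,8a-dimethyl-3-(propan-2-yl)-1,2,3,3a,4,5,8,8a-octahydroazulen-4-yl 3,4,5-trimethoxybenzoate | CC(C)(C)[Si](C)(C)O[C@H]1C[C@](O)(C(C)C)[C@H]2[C@H](OC(=O)c3cc(OC)c(OC)c(OC)c3)CC(C)=CC[C@@]12C | intermediate
24 | (1S,3S,3aR,4R,8aR)-1,3-dihydroxy-6,8a-dimethyl-3-(propan-2-yl)-1,2,3,3a,4,5,8,8a-octahydroazulen-4-yl 3,4,5-trimethoxybenzoate | O[C@H]1C[C@](O)(C(C)C)[C@H]2[C@H](OC(=O)c3cc(OC)c(OC)c(OC)c3)CC(C)=CC[C@@]12C | intermediate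
25 | angelic acid, (2Z)-2-methylbut-2-enoic acid | C/C=C(/C)C(=O)O | starting material
26 | (2Z)-2-methylbut-2-enoic 2,4,6-trichlorobenzoic anhydride | C/C=C(/C)C(=O)OC(=O)c1c(Cl)cc(Cl)cc1Cl | intermediate
27 | (1S,3S,3aR,4R,8aR)-3-hydroxy-6,8a-dimethyl-3-(propan-2-yl)-4-[(3,4,5-trimethoxybenzoyl)oxy]-1,2,3,3a,4,5,8,8a-octahydroazulen-1-yl (2Z)-2-methylbut-2-enoate | C/C=C(/C)C(=O)O[C@H]1C[C@](O)(C(C)C)[C@H]2[C@H](OC(=O)c3cc(OC)c(OC)c(OC)c3)CC(C)=CC[C@@]12C | target

**Step count and risks**

Total step count: 16. Longest linear sequence: 13 steps (steps 1–5 and 9–16, from 1 to 27); the diazo ester branch (steps 6–8) joins at step 9.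

Steps most likely to fail:

1. Step 9. The resident C2 stereocentre or the ketone may erode the catalyst-controlled facial selectivity of the cyclopropanation, the dienyl group may end trans to the vinyl group in a cyclopropane that cannot rearrange, or the carbenoid may react at its vinyl terminus. Fallback: the order of fragment union is changed so that the carbenoid step runs on the achiral, ketone-free diene. It sets out from 5 (with 14): the same Rh2(S-DOSP)4-catalysed cyclopropanation/Cope sequence on the dienal should give methyl (4R)-6-[(tert-butyldimethylsilyl)oxy]-4-formyl-4-methylcyclohepta-1,5-diene-1-carboxylate F1 under pure catalyst control. Boron aldol addition of the enol borinate 7 to the aldehyde of F1 would give methyl (4R)-6-[(tert-butyldimethylsilyl)oxy]-4-[(1S)-1-hydroxy-4-methyl-3-oxopentyl]-4-methylcyclohepta-1,5-diene-1-carboxylate F2, and silylation with TBSOTf and 2,6-lutidine returns to the route at 16.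

2. Step 10. The aldol may revert (retro-aldol) on work-up, the enol ether may be protodesilylated before the C–C bond forms, or the ketone may be attacked on the wrong face. Fallback: a samarium Reformatsky-type ring closure in place of the Lewis acid aldol. It sets out from 16: N-bromosuccinimide in THF at 0 °C converts the silyl enol ether into methyl (4S)-5-bromo-4-{(1S)-1-[(tert-butyldimethylsilyl)oxy]-4-methyl-3-oxopentyl}-4-methyl-6-oxocyclohept-1-ene-1-carboxylate F3 (both C5 epimers). SmI2 in THF at −78 °C then generates the samarium enolate regiospecifically at C5, which should add to the isopropyl ketone through a chelated transition state and return to the route at 17.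

3. Step 16. The angeloyl group may isomerise to the tigloyl group during activation, or the hindered C2 hydroxyl beside the quaternary carbon may fail to be acylated. Fallback: the (Z)-alkene is built after the ester bond. It sets out from 24: esterification with 2-[bis(2,2,2-trifluoroethoxy)phosphoryl]propanoic acid (dicyclohexylcarbodiimide, DMAP, CH2Cl2) gives (1S,3S,3aR,4R,8aR)-1-({2-[bis(2,2,2-trifluoroethoxy)phosphoryl]propanoyl}oxy)-3-hydroxy-6,8a-dimethyl-3-(propan-2-yl)-1,2,3,3a,4,5,8,8a-octahydroazulen-4-yl 3,4,5-trimethoxybenzoate F4 (both epimers at the phosphonate carbon). Still–Gennari olefination with acetaldehyde (KN(SiMe3)2, 18-crown-6, THF, −78 °C) should then give the (Z)-2-methylbut-2-enoate and return to the route at 27.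

**Further compounds**

F1 | step 9 | methyl (4R)-6-[(tert-butyldimethylsilyl)oxy]-4-formyl-4-methylcyclohepta-1,5-diene-1-carboxylate | COC(=O)C1=CC[C@@](C)(C=O)C=C(O[Si](C)(C)C(C)(C)C)C1
F2 | step 9 | methyl (4R)-6-[(tert-butyldimethylsilyl)oxy]-4-[(1S)-1-hydroxy-4-methyl-3-oxopentyl]-4-methylcyclohepta-1,5-diene-1-carboxylate | COC(=O)C1=CC[C@@](C)([C@@H](O)CC(=O)C(C)C)C=C(O[Si](C)(C)C(C)(C)C)C1
F3 | step 10 | methyl (4S)-5-bromo-4-{(1S)-1-[(tert-butyldimethylsilyl)oxy]-4-methyl-3-oxopentyl}-4-methyl-6-oxocyclohept-1-ene-1-carboxylate (both C5 epimers) | COC(=O)C1=CC[C@@](C)([C@@H](O[Si](C)(C)C(C)(C)C)CC(=O)C(C)C)C(Br)C(=O)C1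
F4 | step 16 | (1S,3S,3aR,4R,8aR)-1-({2-[bis(2,2,2-trifluoroethoxy)phosphoryl]propanoyl}oxy)-3-hydroxy-6,8a-dimethyl-3-(propan-2-yl)-1,2,3,3a,4,5,8,8a-octahydroazulen-4-yl 3,4,5-trimethoxybenzoate (both epimers at the phosphonate carbon) | CC(C(=O)O[C@H]1C[C@](O)(C(C)C)[C@H]2[C@H](OC(=O)c3cc(OC)c(OC)c(OC)c3)CC(C)=CC[C@@]12C)P(=O)(OCC(F)(F)F)OCC(F)(F)F
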